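## The problem

Target 16 is a 2'-hydroxychalcone. An (E)-propenone bridge joins C5 of a 2,3-dihydrobenzofuran (ring A with its fused dihydrofuran) to C6 of a 2,2-dimethyl-2H-chromene (ring B with its pyran). Ring A is a contiguously tetrasubstituted benzene: O1 on C7a, the benzylic C3 on C3a, a free hydroxyl on C4 and the acyl group on C5, so four different substituents must be placed in a fixed order. The only stereocenter is C2 (R), which carries the 2-hydroxypropan-2-yl group. No second stereocenter can relay its configuration, so it must come from a catalyst, a reagent or a resolved building block; once set, it is an ether carbon without an acidic hydrogen and should be stable. The fragile parts are the enone (the C4 hydroxyl can add to it to give a flavanone), the electron-rich chromene double bond (acid, hydrogenation, electrophilic oxidants) and the tertiary alcohol beside the C2–O1 bond, which under acid dehydrates or enlarges the ring to a chroman-3-ol. The enone is therefore best made last under base, and strongly acidic steps are avoided once the dihydrofuran exists. The enabling feature is the pair C2/C3: C2 is an ether carbon with one hydrogen, and C3 is a benzylic CH2 on C3a, flanked by the oxygens on C7a and C4. A carbene at C3, made from an aldehyde carbon lying between two phenolic oxygens, can insert into one of the two enantiotopic O–CH2 hydrogens of an achiral ether on the C7a oxygen and so form the C2–C3 bond, the ring and the stereocenter in one event.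

## Retrosynthesis

**Enone.** The Cα=Cβ double bond of the propenone bridge in 16 is cut first, giving methyl ketone 14 and aldehyde 15. The neighbouring cut, between C5 and the carbonyl carbon, would need a Friedel–Crafts cinnamoylation whose Lewis acid endangers the chromene and the tertiary alcohol and which cannot tell C5 from C7. The aldol cut halves the molecule, leaves the stereocenter in 14 alone and makes 15 a purchasable partner. The forward condensation must run on the unprotected phenol and give the E-enone without closing the flavanone.

**Acetyl group.** In 14 the C5–carbonyl bond and the carbonyl–methyl bond are cut in turn, through benzylic alcohol 13 and salicylaldehyde 12, back to phenol 11. Direct acetylation or a Fries rearrangement is the shorter neighbour, but its Lewis acid would ionize the tertiary carbinol beside C2, and C7 is as activated as C5. A magnesium phenoxide-directed formylation uses the C4 hydroxyl as director, and with C3a blocked only C5 is open. Phenol 11 has a trisubstituted ring A and no carbonyl group; the price is three routine steps, none needing a protecting group.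

**Silyl groups.** The two hydroxyls of 11 are masked in 10 as an aryl tert-butyldimethylsilyl ether at C4 and a triethylsilyl ether at the tertiary oxygen. They serve the key step only: the aryl silyl ether has no oxygen-activated C–H bond within reach of C3, and the capped tertiary oxygen cannot undergo O–H insertion. Both should fall to fluoride in one operation.

**C2–C3 bond.** In 10 the bond between the ether carbon C2 and the benzylic C3 is cut, which opens the dihydrofuran and erases the stereocenter. C3 becomes a carbene carbon, written as aryldiazomethane 9, and C2 becomes the O–CH2 group of an achiral ether; 9 is traced through sodium salt 8 to tosylhydrazone 7. Cutting O1–C7a or O1–C2 instead would keep C2 as a preformed stereocenter on an open chain and require an asymmetric oxidation followed by a separate cyclization. The C–C cut leads to a benzaldehyde whose two ortho oxygens are exactly O1 and the C4 oxygen. The forward reaction asks a chiral dirhodium catalyst to choose one of two enantiotopic hydrogens, to use the single activated C–H site five atoms from the carbene, and to outrun dimerization of the diazo compound.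

**Hydrazone and ether.** 7 is cut at the C=N bond to aldehyde 5 and sulfonyl hydrazide 6; 5 is stripped of its silyl groups by way of 4 to diol 3; and the O–CH2 bond of 3 is cut to 2,6-dihydroxybenzaldehyde 1 and epoxide 2. A halide in place of 2 would be a neopentyl-type electrophile, useless in SN2 reactions, whereas the epoxide opens at its CH2 terminus and brings the tertiary oxygen with it. Because 1 is symmetrical there is no regiochemical question; the forward steps only need to stop at mono-alkylation and silylate the phenol and the tertiary alcohol in turn.

## Roads not taken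

**Alternative 1:** The arene of ring A is cut at C4–C5 and C6–C7 (dihydrobenzofuran numbering).
- Forward step: the 2-prenylated bis(trimethylsilyloxy)diene A1 would add to but-3-yn-2-one A2 in a Diels–Alder reaction, and the adduct would aromatize by expelling its methoxy group to give the 3-prenylated dihydroxyacetophenone A3.
- Merits: the acetyl group, both hydroxyls and the prenyl chain arrive in the right order in one step, and the formylation, Grignard and oxidation steps of the chosen plan are not needed.
- Weak points: the cycloaddition does nothing for C2. A3 still needs an enantioselective oxidation of the prenyl alkene and a cyclization in which two phenols and two ring sizes (five-membered against chromanol) compete. A1 is a hydrolytically sensitive diene with a hindered, fully substituted terminus.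
- Comparison: this road is probably two or three steps shorter. The chosen plan sets against it that the C–C bond, the ring and the stereocenter arise together, at a site where only one oxygen and one ring size can take part, and that its arene regiochemistry is fixed by a symmetrical starting material.

**Alternative 2:** The O1–C2 bond of the dihydrofuran is traced to the pyran oxygen of a chroman.
- Forward step: the (3S)-chroman-3-yl mesylate A4 would ionize with participation of the ring oxygen, and hydrolytic opening of the bridged oxonium ion at the tertiary carbon would contract the ring with inversion to A5, which is identical with 14.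
- Merits: the step is stereospecific, the acetyl group is present from the start, and the alcohol behind A4 is accessible in high enantiomeric purity by established asymmetric epoxidation of the corresponding chromene followed by reductive opening. The road is shorter than the chosen one and its source of chirality is proven.
- Weak points: the participating oxygen is para to the acetyl group and thus a poor neighbouring group. The bridged ion can also be opened at the secondary carbon (return to the six-membered ring), lose a proton to an isopropenyl group, or be bypassed by elimination of the mesylate to the chromene. The constitutional outcome is therefore uncertain even though the configuration is not.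
- Comparison: on step count and on certainty of enantiopurity this road is ahead. The chosen plan sets against it a ring closure that can give only the five-membered ring and that never generates a cation next to the tertiary centre.

**Alternative 3:** The C7a–O1 bond is cut.
- Forward step: under carbonate base in a dipolar aprotic solvent the secondary alkoxide of fluoro diol A6 would displace the fluoride para to the acetyl group (SNAr), closing the dihydrofuran to benzyl ether A7 with the stereocenter untouched.
- Merits: the stereocenter would come from an asymmetric dihydroxylation of a trisubstituted prenyl alkene, a reaction of well-known sense and level of induction. The acetyl group both activates the displacement and is needed later. Stereochemically this is the most secure of the four roads.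
- Weak points: A6 is a contiguously tetrasubstituted fluoroarene whose assembly takes several steps of directed metalation or halogen chemistry. The tertiary alkoxide can compete to give the chromanol, the methyl ketone can self-condense under the basic conditions, and the benzyl group must be removed before any alkene is present.
- Comparison: the chosen plan sets against it a four-step, achiral precursor made from a symmetrical phenol and an epoxide. It concedes that its enantioselection is unproven where that of this road is established.

Key step: step 5

Remark 1: 2,2-dimethyl-2H-chromene-6-carbaldehyde 15 is treated as a purchasable compound.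
Remark 2: Rh2(S-PTAD)4 is taken to be the catalyst antipode that leads to (2R); if the sense of induction proves opposite, Rh2(R-PTAD)4 replaces it and nothing else changes.

## Route

Step 1
Reactants: 1 2,6-dihydroxybenzaldehyde; 2 2,2-dimethyloxirane
Product: 3 2-hydroxy-6-(2-hydroxy-2-methylpropoxy)benzaldehyde
Conditions: K2CO3 (0.3 equiv), 2 (1.2 equiv), DMF, 90 °C, sealed tube
Reagents that add atoms: none
Why: Base-catalysed opening of the epoxide by the phenoxide (SN2 at the unhindered CH2 terminus) gives the primary aryl ether and the tertiary alcohol. The two hydroxyls of 1 are equivalent, and 1 is more acidic than 3, so with substoichiometric base and limited epoxide the reaction should stop at the mono-ether.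

Step 2
Reactants: 3 2-hydroxy-6-(2-hydroxy-2-methylpropoxy)benzaldehyde
Product: 4 2-[(tert-butyldimethylsilyl)oxy]-6-(2-hydroxy-2-methylpropoxy)benzaldehyde
Conditions: TBSCl, imidazole, CH2Cl2, 0 °C to rt
Reagents that add atoms: tert-butyldimethylsilyl chloride, CC(C)(C)[Si](C)(C)Cl
Why: Standard silylation of a phenol with a silyl chloride and imidazole; the tertiary alcohol is inert to TBSCl under these conditions, so only the phenol is capped.

Step 3
Reactants: 4 2-[(tert-butyldimethylsilyl)oxy]-6-(2-hydroxy-2-methylpropoxy)benzaldehyde
Product: 5 2-[(tert-butyldimethylsilyl)oxy]-6-[2-methyl-2-(triethylsilyloxy)propoxy]benzaldehyde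
Conditions: TESOTf, 2,6-lutidine, CH2Cl2, −78 to 0 °C
Reagents that add atoms: triethylsilyl trifluoromethanesulfonate, CC[Si](CC)(CC)OS(=O)(=O)C(F)(F)F
Why: Silyl triflates with a hindered pyridine base silylate tertiary alcohols, and the base does not add to the aldehyde. The small triethylsilyl group keeps the surroundings of the O–CH2 group as open as a protected tertiary alcohol allows.

Step 4
Reactants: 5 2-[(tert-butyldimethylsilyl)oxy]-6-[2-methyl-2-(triethylsilyloxy)propoxy]benzaldehyde; 6 4-methylbenzenesulfonohydrazide
Product: 7 N'-[(E)-{2-[(tert-butyldimethylsilyl)oxy]-6-[2-methyl-2-(triethylsilyloxy)propoxy]phenyl}methylidene]-4-methylbenzenesulfonohydrazide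
Conditions: THF, MgSO4, rt
Reagents that add atoms: none
Why: Condensation of an aldehyde with a sulfonyl hydrazide to the sulfonylhydrazone; the neutral conditions leave both silyl ethers intact, and the E isomer is expected as is usual for aldehyde tosylhydrazones.

Step 5
Reactants: 7 N'-[(E)-{2-[(tert-butyldimethylsilyl)oxy]-6-[2-methyl-2-(triethylsilyloxy)propoxy]phenyl}methylidene]-4-methylbenzenesulfonohydrazide
Product: 10 tert-butyldimethyl{[(2R)-2-[2-(triethylsilyloxy)propan-2-yl]-2,3-dihydro-1-benzofuran-4-yl]oxy}silane, via sodium tosylhydrazonide 8 (not isolated), via aryldiazomethane 9 (not isolated)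
Conditions: NaH (1.05 equiv), CH2Cl2, 0 °C to rt; then BnEt3NCl (10 mol%), Rh2(S-PTAD)4 [dirhodium tetrakis((S)-(1-adamantyl)(N-phthalimido)acetate)] (1 mol%), 40 °C
Reagents that add atoms: none
Why: Proposed new method: NaH converts 7 into salt 8, which under phase-transfer conditions loses sulfinate (Bamford–Stevens reaction) to release aryldiazomethane 9 slowly, and the dirhodium tetracarboxylate (divalent rhodium) captures 9 with loss of N2 as a donor carbene at the future C3. With both ortho positions substituted the aryl ring should twist out of the carbene plane and hold the O–CH2 group over the vacant carbene orbital, so that hydride shift and C–C bond formation occur in one asynchronous event through a five-membered transition state (1,5 C–H insertion), forming C2–C3 and closing the dihydrofuran ring. The closest known reaction types are the enantioselective 1,5-insertion of donor/donor rhodium carbenes generated from hydrazones into ether C–H bonds, which gives 2,3-disubstituted dihydrobenzofurans, and the racemic cyclization of ortho-alkoxyaryl carbenes from tosylhydrazone salts; untested are a carbene whose second substituent is hydrogen and a methylene flanked by a quaternary carbon. The C2 stereocenter is set by catalyst control alone: the chiral carboxylate ligands must distinguish the two enantiotopic hydrogens of the O–CH2 group, with the bulky silyloxyisopropyl group expected to take the pseudo-equatorial site of the envelope-like transition state. Site selectivity is secured by the substrate, because the only oxygen-activated C–H bonds within reach are those of the O–CH2 group: the other ortho oxygen carries a silyl group without alpha-oxy hydrogens, and the tertiary oxygen is capped so that O–H insertion is excluded. Slow release of 9 keeps its concentration low and should disfavour azine and stilbene formation.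

Step 6
Reactants: 10 tert-butyldimethyl{[(2R)-2-[2-(triethylsilyloxy)propan-2-yl]-2,3-dihydro-1-benzofuran-4-yl]oxy}silane
Product: 11 (2R)-2-(2-hydroxypropan-2-yl)-2,3-dihydro-1-benzofuran-4-ol
Conditions: TBAF (2.5 equiv), THF, 0 °C to rt
Reagents that add atoms: none
Why: Fluoride-mediated desilylation cleaves the aryl silyl ether and the tertiary triethylsilyl ether in one operation; C2 is an ether carbon without acidifying neighbours and is not at risk.

Step 7
Reactants: 11 (2R)-2-(2-hydroxypropan-2-yl)-2,3-dihydro-1-benzofuran-4-ol
Product: 12 (2R)-4-hydroxy-2-(2-hydroxypropan-2-yl)-2,3-dihydro-1-benzofuran-5-carbaldehyde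
Conditions: MgCl2, Et3N, (CH2O)n, MeCN, reflux; 1 M HCl work-up
Reagents that add atoms: paraformaldehyde (formaldehyde), C=O
Why: Magnesium phenoxide-directed ortho-formylation (Casnati–Skattebøl reaction): formaldehyde is delivered within the magnesium chelate to the position ortho to the hydroxyl, and a second formaldehyde accepts hydride to give the aldehyde. Since C3a is substituted only C5 can react, and the conditions contain no strong acid that could ionize the tertiary alcohol.

Step 8
Reactants: 12 (2R)-4-hydroxy-2-(2-hydroxypropan-2-yl)-2,3-dihydro-1-benzofuran-5-carbaldehyde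
Product: 13 (2R)-5-(1-hydroxyethyl)-2-(2-hydroxypropan-2-yl)-2,3-dihydro-1-benzofuran-4-ol (mixture of the two epimers at the new carbinol carbon)
Conditions: MeMgBr (4 equiv), THF, 0 °C to rt; aq. NH4Cl
Reagents that add atoms: methylmagnesium bromide, C[Mg]Br
Why: Grignard addition to an aldehyde; two equivalents are consumed by the phenol and the tertiary alcohol, and the chelated aldehyde then takes up the methyl group. The new carbinol center is formed without control, which does not matter because it is oxidized in the next step.

Step 9
Reactants: 13 (2R)-5-(1-hydroxyethyl)-2-(2-hydroxypropan-2-yl)-2,3-dihydro-1-benzofuran-4-ol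
Product: 14 1-[(2R)-4-hydroxy-2-(2-hydroxypropan-2-yl)-2,3-dihydro-1-benzofuran-5-yl]ethan-1-one
Conditions: activated MnO2 (excess), CH2Cl2, rt
Reagents that add atoms: none
Why: MnO2 oxidizes benzylic alcohols selectively; the tertiary alcohol cannot be oxidized, and the ketone formed is stabilized by its hydrogen bond to the C4 hydroxyl.

Step 10
Reactants: 14 1-[(2R)-4-hydroxy-2-(2-hydroxypropan-2-yl)-2,3-dihydro-1-benzofuran-5-yl]ethan-1-one; 15 2,2-dimethyl-2H-chromene-6-carbaldehyde
Product: 16 (2E)-3-(2,2-dimethyl-2H-chromen-6-yl)-1-[(2R)-4-hydroxy-2-(2-hydroxypropan-2-yl)-2,3-dihydro-1-benzofuran-5-yl]prop-2-en-1-one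
Conditions: KOH (aq., excess), EtOH, rt; then dilute HCl to pH 5–6 at 0 °C
Reagents that add atoms: none
Why: Claisen–Schmidt condensation (crossed aldol addition and E1cB dehydration) of the methyl ketone enolate with the non-enolizable aldehyde 15; the conjugated (E)-enone is the thermodynamic product. C2 carries no acidic hydrogen and C3 is not conjugated with the ketone, so the stereocenter is untouched.

## Compound list

1 | 2,6-dihydroxybenzaldehyde | O=Cc1c(O)cccc1O | starting material
2 | 2,2-dimethyloxirane | CC1(C)CO1 | starting material
3 | 2-hydroxy-6-(2-hydroxy-2-methylpropoxy)benzaldehyde | O=Cc1c(O)cccc1OCC(C)(C)O | intermediate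
4 | 2-[(tert-butyldimethylsilyl)oxy]-6-(2-hydroxy-2-methylpropoxy)benzaldehyde | O=Cc1c(O[Si](C)(C)C(C)(C)C)cccc1OCC(C)(C)O | intermediate
5 | 2-[(tert-butyldimethylsilyl)oxy]-6-[2-methyl-2-(triethylsilyloxy)propoxy]benzaldehyde | O=Cc1c(O[Si](C)(C)C(C)(C)C)cccc1OCC(C)(C)O[Si](CC)(CC)CC | intermediate
6 | 4-methylbenzenesulfonohydrazide | Cc1ccc(cc1)S(=O)(=O)NN | starting material
7 | N'-[(E)-{2-[(tert-butyldimethylsilyl)oxy]-6-[2-methyl-2-(triethylsilyloxy)propoxy]phenyl}methylidene]-4-methylbenzenesulfonohydrazide | Cc1ccc(cc1)S(=O)(=O)N/N=C/c1c(O[Si](C)(C)C(C)(C)C)cccc1OCC(C)(C)O[Si](CC)(CC)CC | intermediate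
8 | sodium salt of tosylhydrazone 7 (deprotonated at the sulfonamide nitrogen) | Cc1ccc(cc1)S(=O)(=O)[N-]/N=C/c1c(O[Si](C)(C)C(C)(C)C)cccc1OCC(C)(C)O[Si](CC)(CC)CC.[Na+] | intermediate
9 | tert-butyl{2-(diazomethyl)-3-[2-methyl-2-(triethylsilyloxy)propoxy]phenoxy}dimethylsilane | [N-]=[N+]=Cc1c(O[Si](C)(C)C(C)(C)C)cccc1OCC(C)(C)O[Si](CC)(CC)CC | intermediate
10 | tert-butyldimethyl{[(2R)-2-[2-(triethylsilyloxy)propan-2-yl]-2,3-dihydro-1-benzofuran-4-yl]oxy}silane | CC(C)(O[Si](CC)(CC)CC)[C@H]1Cc2c(O[Si](C)(C)C(C)(C)C)cccc2O1 | intermediate
11 | (2R)-2-(2-hydroxypropan-2-yl)-2,3-dihydro-1-benzofuran-4-ol | CC(C)(O)[C@H]1Cc2c(O)cccc2O1 | intermediate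
12 | (2R)-4-hydroxy-2-(2-hydroxypropan-2-yl)-2,3-dihydro-1-benzofuran-5-carbaldehyde | CC(C)(O)[C@H]1Cc2c(O)c(C=O)ccc2O1 | intermediate
13 | (2R)-5-(1-hydroxyethyl)-2-(2-hydroxypropan-2-yl)-2,3-dihydro-1-benzofuran-4-ol, both epimers at the carbinol carbon | CC(O)c1ccc2c(c1O)C[C@H](C(C)(C)O)O2 | intermediate
14 | 1-[(2R)-4-hydroxy-2-(2-hydroxypropan-2-yl)-2,3-dihydro-1-benzofuran-5-yl]ethan-1-one | CC(=O)c1ccc2c(c1O)C[C@H](C(C)(C)O)O2 | intermediate
15 | 2,2-dimethyl-2H-chromene-6-carbaldehyde | CC1(C)C=Cc2cc(C=O)ccc2O1 | starting material
16 | (2E)-3-(2,2-dimethyl-2H-chromen-6-yl)-1-[(2R)-4-hydroxy-2-(2-hydroxypropan-2-yl)-2,3-dihydro-1-benzofuran-5-yl]prop-2-en-1-one | CC1(C)C=Cc2cc(/C=C/C(=O)c3ccc4c(c3O)C[C@H](C(C)(C)O)O4)ccc2O1 | target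

## Step count and risks

Total: 10 steps. Longest linear sequence: 10 steps (1 to 16); 2, 6 and 15 enter as purchased reagents.

**Step 5 (key step).** Two things are most likely to go wrong. The first is poor discrimination between the two enantiotopic hydrogens, because the carbene carries hydrogen as its second substituent and its aryl group is twisted by two ortho substituents. The second is slow insertion at a methylene that is hindered by the quaternary neighbour and inductively deactivated by the beta-silyloxy group, so that dimerization to azine or stilbene, or capture of the carbene by sulfinate, takes over. The fallback uses known chemistry without any C–H insertion; it sets out from 1 and comes back at 11. Alkylation of 1 with methyl bromoacetate (K2CO3, DMF, 90 °C) is followed in the same flask by intramolecular aldol condensation of the aryloxyacetate onto the aldehyde. This forms the same C2–C3 bond and gives methyl 4-hydroxy-1-benzofuran-2-carboxylate F1. Magnesium in methanol reduces the C2–C3 double bond to racemic methyl 4-hydroxy-2,3-dihydro-1-benzofuran-2-carboxylate F2. Resolution by preparative chromatography on a chiral stationary phase gives methyl (2R)-4-hydroxy-2,3-dihydro-1-benzofuran-2-carboxylate F3, and excess MeMgBr (THF, 0 °C) turns the ester into the tertiary alcohol 11. The route continues with step 7.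

**Step 1.** Over-alkylation to the bis-ether, and sluggish opening of the hindered epoxide at a temperature the hydroxy aldehyde tolerates, are the likely failures. The fallback builds the ether with a reactive allylic halide and creates the tertiary alcohol afterwards; it sets out from 1 and comes back at 4. Alkylation of 1 with 3-chloro-2-methylprop-1-ene (K2CO3, acetone, 50 °C) gives 2-hydroxy-6-[(2-methylprop-2-en-1-yl)oxy]benzaldehyde F4. Silylation (TBSCl, imidazole) gives 2-[(tert-butyldimethylsilyl)oxy]-6-[(2-methylprop-2-en-1-yl)oxy]benzaldehyde F5. Mukaiyama hydration of the 1,1-disubstituted alkene (Co(acac)2, PhSiH3, O2, THF, rt) places the hydroxyl at the tertiary carbon and gives 4.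

**Step 7.** The very electron-rich magnesium phenoxide of 11 may react further with formaldehyde (diarylmethane formation), or the formylation may stall with the tertiary alcohol bound to magnesium. The fallback replaces electrophilic formylation by directed ortho-metalation and bypasses steps 7 to 9; it sets out from 11 and comes back at 14. Both hydroxyls are protected (MOMCl, iPr2NEt, CH2Cl2, 40 °C) to give (2R)-4-(methoxymethoxy)-2-[2-(methoxymethoxy)propan-2-yl]-2,3-dihydro-1-benzofuran F6. Lithiation ortho to the aryl methoxymethyl ether (n-BuLi, TMEDA, THF, −78 to 0 °C), which with C3a blocked is C5, and quenching with N-methoxy-N-methylacetamide give 1-[(2R)-4-(methoxymethoxy)-2-[2-(methoxymethoxy)propan-2-yl]-2,3-dihydro-1-benzofuran-5-yl]ethan-1-one F7. Dilute HCl in MeOH (40 °C) removes both acetals and gives 14.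

**Step 10.** Conjugate addition of the C4 phenoxide to the new enone (flavanone formation) and slow condensation are the likely failures, since the ketone reacts as a phenoxide and the aldehyde is deactivated by its para oxygen. The fallback masks the phenol during the condensation; it sets out from 14 and comes back at 16. Etherification (MOMCl, K2CO3, acetone, reflux) gives 1-[(2R)-2-(2-hydroxypropan-2-yl)-4-(methoxymethoxy)-2,3-dihydro-1-benzofuran-5-yl]ethan-1-one F8. Condensation with 15 (KOH, EtOH, rt) gives (2E)-3-(2,2-dimethyl-2H-chromen-6-yl)-1-[(2R)-2-(2-hydroxypropan-2-yl)-4-(methoxymethoxy)-2,3-dihydro-1-benzofuran-5-yl]prop-2-en-1-one F9, which cannot cyclize. Mild acid (HCl, MeOH, rt to 40 °C) cleaves the chelation-activated acetal and gives 16.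

## Further compounds

F1 | step 5 | methyl 4-hydroxy-1-benzofuran-2-carboxylate | COC(=O)c1cc2c(O)cccc2o1
F2 | step 5 | methyl 4-hydroxy-2,3-dihydro-1-benzofuran-2-carboxylate (racemic) | COC(=O)C1Cc2c(O)cccc2O1
F3 | step 5 | methyl (2R)-4-hydroxy-2,3-dihydro-1-benzofuran-2-carboxylate | COC(=O)[C@H]1Cc2c(O)cccc2O1
F4 | step 1 | 2-hydroxy-6-[(2-methylprop-2-en-1-yl)oxy]benzaldehyde | O=Cc1c(O)cccc1OCC(C)=C
F5 | step 1 | 2-[(tert-butyldimethylsilyl)oxy]-6-[(2-methylprop-2-en-1-yl)oxy]benzaldehyde | O=Cc1c(O[Si](C)(C)C(C)(C)C)cccc1OCC(C)=C
F6 | step 7 | (2R)-4-(methoxymethoxy)-2-[2-(methoxymethoxy)propan-2-yl]-2,3-dihydro-1-benzofuran | COCOC(C)(C)[C@H]1Cc2c(OCOC)cccc2O1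
F7 | step 7 | 1-[(2R)-4-(methoxymethoxy)-2-[2-(methoxymethoxy)propan-2-yl]-2,3-dihydro-1-benzofuran-5-yl]ethan-1-one | CC(=O)c1ccc2c(c1OCOC)C[C@H](C(C)(C)OCOC)O2
F8 | step 10 | 1-[(2R)-2-(2-hydroxypropan-2-yl)-4-(methoxymethoxy)-2,3-dihydro-1-benzofuran-5-yl]ethan-1-one | CC(=O)c1ccc2c(c1OCOC)C[C@H](C(C)(C)O)O2
F9 | step 10 | (2E)-3-(2,2-dimethyl-2H-chromen-6-yl)-1-[(2R)-2-(2-hydroxypropan-2-yl)-4-(methoxymethoxy)-2,3-dihydro-1-benzofuran-5-yl]prop-2-en-1-one | CC1(C)C=Cc2cc(/C=C/C(=O)c3ccc4c(c3OCOC)C[C@H](C(C)(C)O)O4)ccc2O1
A1 | alternative 1 | 1-methoxy-2-(3-methylbut-2-en-1-yl)-1,3-bis(trimethylsilyloxy)buta-1,3-diene | COC(O[Si](C)(C)C)=C(CC=C(C)C)C(=C)O[Si](C)(C)C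
A2 | alternative 1 | but-3-yn-2-one | CC(=O)C#C
A3 | alternative 1 | 1-[2,4-dihydroxy-3-(3-methylbut-2-en-1-yl)phenyl]ethan-1-one | CC(=O)c1ccc(O)c(CC=C(C)C)c1O
A4 | alternative 2 | (3S)-6-acetyl-5-hydroxy-2,2-dimethyl-3,4-dihydro-2H-1-benzopyran-3-yl methanesulfonate | CC(=O)c1ccc2c(c1O)C[C@H](OS(C)(=O)=O)C(C)(C)O2
A5 | alternative 2 | 1-[(2R)-4-hydroxy-2-(2-hydroxypropan-2-yl)-2,3-dihydro-1-benzofuran-5-yl]ethan-1-one (identical with 14) | CC(=O)c1ccc2c(c1O)C[C@H](C(C)(C)O)O2
A6 | alternative 3 | 1-[2-(benzyloxy)-3-[(2R)-2,3-dihydroxy-3-methylbutyl]-4-fluorophenyl]ethan-1-one | CC(=O)c1ccc(F)c(C[C@H](C(C)(C)O)O)c1OCc1ccccc1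
A7 | alternative 3 | 1-[(2R)-4-(benzyloxy)-2-(2-hydroxypropan-2-yl)-2,3-dihydro-1-benzofuran-5-yl]ethan-1-one | CC(=O)c1ccc2c(c1OCc3ccccc3)C[C@H](C(C)(C)O)O2
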